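A direct plan would start from 1,2,3,4-tetramethoxybenzene A1, make 2,3,4,5-tetramethoxyphenol A2 by lithiation, borylation and peroxide oxidation, and acylate it with a methoxyacetyl donor under Fries conditions to 1-(2-hydroxy-3,4,5,6-tetramethoxyphenyl)-2-methoxyethan-1-one A3.
A formamide acetal would then close ring C to 3,5,6,7,8-pentamethoxy-4H-chromen-4-one A4, and ring B would be attached last by metalation of C2 and cross-coupling with 1-iodo-2,4-dimethoxybenzene A5.
Weak point 1, the phenol synthesis that would turn A1 into A2: three operations (metalation, borylation, oxidation) would build no bond of the skeleton and only install the oxygen that later becomes O1.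
Weak point 2, the Fries rearrangement that would lead from A2 to A3: a hot Lewis acid would act next to four methoxy groups, the acyl group would have to enter between OH and OMe, and the α-methoxyacyl cation could decarbonylate; ether cleavage next to the new chelating carbonyl would be hard to exclude.
Weak point 3, the final C2 arylation of A4 with A5: the whole linear sequence would be staked on joining a metalated chromone, flanked by the 3-methoxy group and liable to ring opening, to an ortho-substituted, electron-rich aryl iodide.

**Retrosynthetic overview**
Key disconnection: the O1–C8a bond of ring C. C8a is the only hydrogen-bearing carbon of a 2,3,4,5-tetramethoxybenzoyl group, and O1 is the carbonyl oxygen of a 2,4-dimethoxybenzoyl group, so an anodic dehydrogenative C–O coupling within the open-chain 2-methoxy-1,3-diaryl-1,3-dione 7 would close ring C as the last event.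
Dione 7 would come from C2–C3 bond formation, by aroylation of the enolate of ketone 4 with ring B as its acid chloride 5; ketone 4 would come from C4–C4a bond formation between lithiated 1 and a methoxyacetyl Weinreb amide.
Ring order: rings A and B are bought and ring C is formed last; no chromone appears before the final step.
No phenol is made, so the borylation/oxidation run-up and the Fries step disappear, and ring B enters early as a simple acyl donor, so no late cross-coupling at a hindered C2 is needed.

Key step: step 3

Remark: the target is achiral; the only stereocentre on the way (C2 of dione 7) is racemic, labile, and removed in step 3. Flavone numbering (O1, C2, C3, C4, C4a, C5–C8, C8a, ring B primed) is used for the atoms of the open-chain precursors as well.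

Step 1
Reactants: 1 1,2,3,4-tetramethoxybenzene; 2 N,2-dimethoxy-N-methylacetamide
Product: 4 2-methoxy-1-(2,3,4,5-tetramethoxyphenyl)ethan-1-one, via aryllithium 3 (not isolated)
Conditions: n-BuLi (1.1 equiv), TMEDA, THF, 0 °C; then 2, −78 °C → 0 °C; then 1 M HCl
Reagents that add atoms: none
Why: Directed ortho-metalation followed by Weinreb ketone synthesis: the two ring C–H positions of 1 are equivalent and each lies ortho to a methoxy group, so a single aryllithium should form, and its adduct with the Weinreb amide is a stable lithium chelate that releases the ketone only on acidic work-up, which rules out over-addition; no stereocentre is formed.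

Step 2
Reactants: 4 2-methoxy-1-(2,3,4,5-tetramethoxyphenyl)ethan-1-one; 5 2,4-dimethoxybenzoyl chloride
Product: 7 1-(2,4-dimethoxyphenyl)-2-methoxy-3-(2,3,4,5-tetramethoxyphenyl)propane-1,3-dione, via lithium enolate 6 (not isolated)
Conditions: LiN(SiMe3)2 (2.2 equiv), THF, −78 °C; then 5, −78 °C → 0 °C; then 1 M HCl
Reagents that add atoms: none
Why: Claisen-type C-acylation of a preformed lithium enolate with an acid chloride: 4 has a single enolisable position, the chelated (Z)-enolate should attack the aroyl chloride at carbon, and the second equivalent of base takes up the more acidic 1,3-dione as it forms, so that neither proton transfer to unreacted enolate nor a second acylation should occur; the new C2 stereocentre is racemic and labile by enolisation, which is irrelevant because it becomes sp2 in step 3.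

Step 3
Reactants: 7 1-(2,4-dimethoxyphenyl)-2-methoxy-3-(2,3,4,5-tetramethoxyphenyl)propane-1,3-dione
Product: 8 2-(2,4-dimethoxyphenyl)-3,5,6,7,8-pentamethoxy-4H-chromen-4-one
Conditions: constant-current electrolysis (undivided cell, graphite anode, platinum cathode, about 2.2 F per mol), n-Bu4NPF6, dry (CF3)2CHOH/CH2Cl2, rt
Reagents that add atoms: none
Why: Proposed new method: anodic one-electron oxidation in the fluorinated alcohol should occur at the tetramethoxybenzoyl ring, the most electron-rich π system of 7, and give an arene radical cation whose only unsubstituted carbon (the future C8a, ortho and para to methoxy groups) is attacked by the oxygen of the 2,4-dimethoxybenzoyl carbonyl or of its enol; a second electron transfer and loss of the C8a and C3 protons should then give the aromatic pyranone, with hydrogen evolved at the cathode. The closest known reaction types are dehydrogenative C–O cyclisations of electron-rich arenes that carry a tethered oxygen nucleophile (anodic lactonisation of biaryl-2-carboxylic acids to benzocoumarins, anodic benzoxazole formation from anilides, FeCl3-mediated closure of α-(alkoxyaryl) ketones to benzofurans) and the capture of alkoxyarene radical cations by β-dicarbonyl compounds in fluorinated alcohols. Ring C closes by O1–C8a bond formation through a six-membered transition state (6-exo-trig if the C8–C8a bond of the oxidised arene is taken as the acceptor), whereas closure through C3 would need a four-membered ring and cannot compete. No stereocentre is formed and the labile one at C2 of 7 disappears. The step needs selectivity for ring A over ring B and for the arene over the C2–H position: ring A has the lower oxidation potential and its free carbon is activated by ortho and para methoxy groups, while the free ortho carbon of ring B (C6') is meta to both of its methoxy groups. The base-free, weakly nucleophilic medium keeps the dione un-ionised, so that enolate oxidation at C2 should stay slow, and the limited charge should protect ring A of the product from further oxidation.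

**Compound list**
1 | 1,2,3,4-tetramethoxybenzene | COc1ccc(OC)c(OC)c1OC | starting material
2 | N,2-dimethoxy-N-methylacetamide (Weinreb amide of methoxyacetic acid) | COCC(=O)N(C)OC | starting material
3 | (2,3,4,5-tetramethoxyphenyl)lithium | [Li]c1cc(OC)c(OC)c(OC)c1OC | intermediate
4 | 2-methoxy-1-(2,3,4,5-tetramethoxyphenyl)ethan-1-one | COCC(=O)c1cc(OC)c(OC)c(OC)c1OC | intermediate
5 | 2,4-dimethoxybenzoyl chloride | COc1ccc(C(=O)Cl)c(OC)c1 | starting material
6 | lithium (Z)-2-methoxy-1-(2,3,4,5-tetramethoxyphenyl)ethen-1-olate (chelated geometry as expected, of no consequence) | [Li]O/C(=C\OC)c1cc(OC)c(OC)c(OC)c1OC | intermediate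
7 | 1-(2,4-dimethoxyphenyl)-2-methoxy-3-(2,3,4,5-tetramethoxyphenyl)propane-1,3-dione (racemic at C2, keto–enol mixture, drawn as the diketone) | COc1ccc(C(=O)C(OC)C(=O)c2cc(OC)c(OC)c(OC)c2OC)c(OC)c1 | intermediate
8 | 2-(2,4-dimethoxyphenyl)-3,5,6,7,8-pentamethoxy-4H-chromen-4-one (3,5,6,7,8,2',4'-heptamethoxyflavone, achiral) | COc1ccc(-c2oc3c(OC)c(OC)c(OC)c(OC)c3c(=O)c2OC)c(OC)c1 | target

Total step count: 3
Longest linear sequence: 3 steps (1 → 4 → 7 → 8)

**Steps most likely to fail**

Step 3 (proposed method). Oxidation may take place at the doubly activated C2–H or on ring B instead of ring A, the oxygen may add to the methoxy-bearing ortho carbon of ring A, or ring A of the product may be oxidised further to a quinone. The fallback uses known chemistry, sets out from 4 and comes back at 8; it places a halogen where the anode was meant to act. Ring bromination of 4 at its only aromatic C–H (NBS, MeCN, rt) should give 1-(2-bromo-3,4,5,6-tetramethoxyphenyl)-2-methoxyethan-1-one F1. Aroylation of F1 with 5 under the conditions of step 2 should give 1-(2-bromo-3,4,5,6-tetramethoxyphenyl)-3-(2,4-dimethoxyphenyl)-2-methoxypropane-1,3-dione F2. The known copper-catalysed intramolecular Ullmann O-arylation of 1-(2-bromoaryl)-1,3-diones (CuI, 1,10-phenanthroline, K2CO3, DMF, 100 °C) would then close ring C to 8.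

Step 2. The chelated α-methoxy enolate may be acylated at oxygen to an enol ester, or the acid chloride may be consumed by the silylamide. The fallback sets out from 4 and comes back at 7. Aldol addition of enolate 6 to 2,4-dimethoxybenzaldehyde (THF, −78 °C) should give 3-(2,4-dimethoxyphenyl)-3-hydroxy-2-methoxy-1-(2,3,4,5-tetramethoxyphenyl)propan-1-one F3 as a mixture of racemic diastereomers. Oxidation of its benzylic alcohol with Dess–Martin periodinane (CH2Cl2, rt) would give 7. An aldehyde can only be attacked at carbon, so the C-versus-O question does not arise.

Step 1. The basic aryllithium may be quenched by proton transfer from the Weinreb amide, or lithiation may be incomplete or go twice. The fallback sets out from 1 and comes back at 4. Monobromination (NBS, MeCN, rt) should give 1-bromo-2,3,4,5-tetramethoxybenzene F4. Magnesium insertion (Mg, LiCl, THF) should give (2,3,4,5-tetramethoxyphenyl)magnesium bromide F5. Acylation of this less basic, stoichiometrically defined nucleophile with 2 (0 °C, then 1 M HCl) would give 4.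

**Further compounds**
F1 | step 3 | 1-(2-bromo-3,4,5,6-tetramethoxyphenyl)-2-methoxyethan-1-one | COCC(=O)c1c(Br)c(OC)c(OC)c(OC)c1OC
F2 | step 3 | 1-(2-bromo-3,4,5,6-tetramethoxyphenyl)-3-(2,4-dimethoxyphenyl)-2-methoxypropane-1,3-dione (racemic at C2) | COc1ccc(C(=O)C(OC)C(=O)c2c(Br)c(OC)c(OC)c(OC)c2OC)c(OC)c1
F3 | step 2 | 3-(2,4-dimethoxyphenyl)-3-hydroxy-2-methoxy-1-(2,3,4,5-tetramethoxyphenyl)propan-1-one (mixture of racemic diastereomers) | COc1ccc(C(O)C(OC)C(=O)c2cc(OC)c(OC)c(OC)c2OC)c(OC)c1
F4 | step 1 | 1-bromo-2,3,4,5-tetramethoxybenzene | COc1cc(Br)c(OC)c(OC)c1OC
F5 | step 1 | (2,3,4,5-tetramethoxyphenyl)magnesium bromide | COc1cc([Mg]Br)c(OC)c(OC)c1OC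
A1 | direct plan | 1,2,3,4-tetramethoxybenzene | COc1ccc(OC)c(OC)c1OC
A2 | direct plan | 2,3,4,5-tetramethoxyphenol | COc1cc(O)c(OC)c(OC)c1OC
A3 | direct plan | 1-(2-hydroxy-3,4,5,6-tetramethoxyphenyl)-2-methoxyethan-1-one | COCC(=O)c1c(O)c(OC)c(OC)c(OC)c1OC
A4 | direct plan | 3,5,6,7,8-pentamethoxy-4H-chromen-4-one | COc1coc2c(OC)c(OC)c(OC)c(OC)c2c1=O
A5 | direct plan | 1-iodo-2,4-dimethoxybenzene | COc1ccc(I)c(OC)c1
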